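The side-chain 1,3-diol (C4'–OH and C6'–OH flanking the C5' methylene) is traced back to two C–B bonds. The C5'–C6' bond is made by lithiation–borylation: a sparteine-complexed α-lithiated decyl benzoate (the C6' carbenoid) captures the primary boron of a 1,2-bis(boronic ester) spanning C4'/C5'. A stereospecific 1,2-shift then joins the two ten-carbon halves and fixes C6', and oxidation in the same flask unveils both carbinols. The precursor is a bis(pinacol boronate) from catalytic diboration of a terminal alkene that already carries C2' (as a silyl ether) and the dihydropyranone ring masked as its 2-methoxy acetal.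

Key step: step 7

Remarks. Locants: the lactone ring is O1, C2–C6; the side chain is C1'–C15' counted from the ring. These locants are kept for all intermediates in the discussion, although the systematic names renumber the ring. Assumption: in the three catalytic enantioselective steps (2, 4 and 6) the drawn product configuration is binding. The catalyst antipodes named are those expected to deliver it by analogy with simple aldehydes, 3-alkoxypropanols and 1-alkenes. For step 6 the ligand antipode is the one that turns R–CH=CH2 into the precursor of the (S)-1,2-diol.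

Step 1
Reactants: 1 decan-1-ol
Product: 2 decyl 2,4,6-triisopropylbenzoate
Conditions: 2,4,6-triisopropylbenzoic acid, PPh3, diisopropyl azodicarboxylate, THF, 0 °C → rt
Reagents that add atoms: 2,4,6-triisopropylbenzoic acid, CC(C)c1cc(C(C)C)c(C(=O)O)c(C(C)C)c1
Why: Mitsunobu esterification of a primary alcohol; the hindered aryl ester later directs α-lithiation and acts as the leaving group.

Step 2
Reactants: 3 3-(tert-butyldimethylsilyloxy)propanal; 4 (E)-1-methoxybuta-1,3-diene
Product: 5 tert-butyl{2-[(2S,6R)-6-methoxy-3,6-dihydro-2H-pyran-2-yl]ethoxy}dimethylsilane (cis acetal)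
Conditions: [CrCl(L)] (3 mol %; L = Schiff-base dianion from (1S,2R)-1-aminoindan-2-ol and 3-(1-adamantyl)-2-hydroxy-5-methylbenzaldehyde), 4 Å molecular sieves, neat, rt
Reagents that add atoms: none
Why: Catalytic enantioselective hetero-Diels–Alder reaction; the trivalent chromium Lewis acid binds the aldehyde, the endo [4+2] addition gives the cis-2,6 acetal, and the catalyst antipode sets C6 (S).

Step 3
Reactants: 5 cis acetal silyl ether
Product: 6 2-[(2S,6R)-6-methoxy-3,6-dihydro-2H-pyran-2-yl]ethan-1-ol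
Conditions: Bu4NF, THF, 0 °C → rt; chromatography on base-washed silica
Reagents that add atoms: none
Why: Fluoride desilylation of the primary silyl ether; the basic medium leaves the acid-labile allylic acetal untouched.

Step 4
Reactants: 6 acetal alcohol; 7 allyl acetate
Product: 8 (2S)-1-[(2S,6R)-6-methoxy-3,6-dihydro-2H-pyran-2-yl]pent-4-en-2-ol
Conditions: Ir(η3-allyl)[(S)-Cl,MeO-BIPHEP](4-chloro-3-nitrobenzoate-C,O) (5 mol %, preformed from [Ir(cod)Cl]2), K3PO4 (1 equiv), H2O (5 equiv), THF, 70 °C
Reagents that add atoms: none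
Why: Iridium-catalysed transfer-hydrogenative carbonyl allylation from the alcohol oxidation level; the transient aldehyde is allylated through a closed chair transition state under catalyst control, which should set C2' (S), anti to the C6 oxygen, while stoichiometric phosphate keeps the acetal away from the acetic acid formed.

Step 5
Reactants: 8 homoallylic alcohol
Product: 9 tert-butyl({(2S)-1-[(2S,6R)-6-methoxy-3,6-dihydro-2H-pyran-2-yl]pent-4-en-2-yl}oxy)dimethylsilane
Conditions: TBSCl, imidazole, DMF, rt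
Reagents that add atoms: tert-butyldimethylsilyl chloride, CC(C)(C)[Si](C)(C)Cl
Why: Standard silylation of a secondary alcohol; the ether blocks the C2' oxygen from closing onto the acetal carbon C2 and from quenching the carbenoid in step 7.

Step 6
Reactants: 9 silyl ether alkene
Product: 10 tert-butyl({(2S,4R)-1-[(2S,6R)-6-methoxy-3,6-dihydro-2H-pyran-2-yl]-4,5-bis(4,4,5,5-tetramethyl-1,3,2-dioxaborolan-2-yl)pentan-2-yl}oxy)dimethylsilane
Conditions: B2pin2, Pt(dba)3 (3 mol %), 3,5-diisopropylphenyl-TADDOL phenylphosphonite (6 mol %; antipode as fixed in the remarks), THF, 60 °C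
Reagents that add atoms: bis(pinacolato)diboron, CC1(C)OB(OC1(C)C)B1OC(C)(C)C(C)(C)O1
Why: Platinum-catalysed enantioselective alkene diboration (B–B oxidative addition to zerovalent platinum, alkene insertion, reductive elimination); the chiral phosphonite selects the alkene face and sets the C4' boronate (R), and the cis-disubstituted ring alkene is far less reactive than the monosubstituted one.

Step 7
Reactants: 2 decyl 2,4,6-triisopropylbenzoate; 10 1,2-bis(boronic ester)
Product: 14 (2S,4R,6S)-2-(tert-butyldimethylsilyloxy)-1-[(2S,6R)-6-methoxy-3,6-dihydro-2H-pyran-2-yl]pentadecane-4,6-diol, via lithiated benzoate 11 (not isolated), via boronate complex 12 (not isolated), via bis(boronic ester) 13 (not isolated)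
Conditions: 2, sBuLi, (+)-sparteine, Et2O, −78 °C; then 10, −78 °C → 35 °C; then NaOH, H2O2, THF/H2O, 0 °C → rt
Reagents that add atoms: hydrogen peroxide, OO
Why: Lithiation–borylation: sBuLi/(+)-sparteine removes one enantiotopic α-proton of 2 to give the configurationally stable carbenoid 11, which adds with retention to the less hindered primary boron of 10, and on warming the C5' methylene migrates from boron to C6' antiperiplanar to the departing benzoate (inversion at C6'), forming the C5'–C6' bond. The closest known reaction type is the regioselective homologation of diboration-derived 1,2-bis(pinacol boronates) with sparteine-derived lithiated benzoates followed by oxidation to 1,3-diols. No ring is closed. C6' is set by the reagent (the sparteine antipode, then the stereospecific retention–inversion sequence) and C4' from step 6 is carried through; both C–B bonds are oxidised with retention, which should give the anti C4'/C6' diol with C6' (S). The step needs chemoselection between the two boron atoms, which the steric difference between the primary and the secondary pinacol boronate secures, and it needs the rest of 10 to ignore a basic carbenoid and alkaline peroxide, which the silyl ether and the methyl acetal (the reason the lactone is carried masked) secure.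

Step 8
Reactants: 14 acetal diol
Product: 15 (6S)-6-[(2S,4R,6S)-2-(tert-butyldimethylsilyloxy)-4,6-dihydroxypentadecyl]-5,6-dihydro-2H-pyran-2-ol (anomer mixture)
Conditions: pyridinium p-toluenesulfonate (cat.), acetone/H2O, rt → 40 °C
Reagents that add atoms: water, O
Why: Acid-catalysed hydrolysis of the allylic mixed acetal through an allyl-stabilised oxocarbenium ion to the lactol; the C2' silyl ether is retained so that the C2' oxygen cannot close onto C2.

Step 9
Reactants: 15 lactol
Product: 16 (6S)-6-[(2S,4R,6S)-2-(tert-butyldimethylsilyloxy)-4,6-dihydroxypentadecyl]-5,6-dihydro-2H-pyran-2-one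
Conditions: activated MnO2, CH2Cl2, rt
Reagents that add atoms: none
Why: Chemoselective manganese dioxide oxidation of the allylic lactol hydroxyl to the α,β-unsaturated δ-lactone; the isolated secondary carbinols at C4' and C6' are not oxidised.

Step 10
Reactants: 16 silyl-protected lactone
Product: 17 (6S)-6-[(2S,4R,6S)-2,4,6-trihydroxypentadecyl]-5,6-dihydro-2H-pyran-2-one
Conditions: HF·pyridine, pyridine/THF, 0 °C → rt
Reagents that add atoms: none
Why: Fluoride-driven desilylation under buffered, non-basic conditions, chosen to avoid oxa-Michael addition of the freed C2' hydroxyl to C4 and opening of the lactone.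

Compound list
1 | decan-1-ol | CCCCCCCCCCO | starting material
2 | decyl 2,4,6-triisopropylbenzoate | CCCCCCCCCCOC(=O)c1c(C(C)C)cc(C(C)C)cc1C(C)C | intermediate
3 | 3-(tert-butyldimethylsilyloxy)propanal | CC(C)(C)[Si](C)(C)OCCC=O | starting material
4 | (E)-1-methoxybuta-1,3-diene | CO/C=C/C=C | starting material
5 | tert-butyl{2-[(2S,6R)-6-methoxy-3,6-dihydro-2H-pyran-2-yl]ethoxy}dimethylsilane | CC(C)(C)[Si](C)(C)OCC[C@@H]1CC=C[C@H](OC)O1 | intermediate
6 | 2-[(2S,6R)-6-methoxy-3,6-dihydro-2H-pyran-2-yl]ethan-1-ol | OCC[C@@H]1CC=C[C@H](OC)O1 | intermediate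
7 | allyl acetate | C=CCOC(C)=O | starting material
8 | (2S)-1-[(2S,6R)-6-methoxy-3,6-dihydro-2H-pyran-2-yl]pent-4-en-2-ol | C=CC[C@H](O)C[C@@H]1CC=C[C@H](OC)O1 | intermediate
9 | tert-butyl({(2S)-1-[(2S,6R)-6-methoxy-3,6-dihydro-2H-pyran-2-yl]pent-4-en-2-yl}oxy)dimethylsilane | C=CC[C@H](O[Si](C)(C)C(C)(C)C)C[C@@H]1CC=C[C@H](OC)O1 | intermediate
10 | tert-butyl({(2S,4R)-1-[(2S,6R)-6-methoxy-3,6-dihydro-2H-pyran-2-yl]-4,5-bis(4,4,5,5-tetramethyl-1,3,2-dioxaborolan-2-yl)pentan-2-yl}oxy)dimethylsilane | CC1(C)OB(C[C@@H](B2OC(C)(C)C(C)(C)O2)C[C@H](O[Si](C)(C)C(C)(C)C)C[C@@H]2CC=C[C@H](OC)O2)OC1(C)C | intermediate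
11 | (R)-1-lithiodecyl 2,4,6-triisopropylbenzoate, (+)-sparteine complex (sparteine not drawn) | CCCCCCCCC[C@@H]([Li])OC(=O)c1c(C(C)C)cc(C(C)C)cc1C(C)C | intermediate
12 | lithium boronate complex of 11 with the primary boron of 10 | CCCCCCCCC[C@H](OC(=O)c1c(C(C)C)cc(C(C)C)cc1C(C)C)[B-]1(C[C@@H](B2OC(C)(C)C(C)(C)O2)C[C@H](O[Si](C)(C)C(C)(C)C)C[C@@H]2CC=C[C@H](OC)O2)OC(C)(C)C(C)(C)O1.[Li+] | intermediate
13 | tert-butyl({(2S,4R,6S)-1-[(2S,6R)-6-methoxy-3,6-dihydro-2H-pyran-2-yl]-4,6-bis(4,4,5,5-tetramethyl-1,3,2-dioxaborolan-2-yl)pentadecan-2-yl}oxy)dimethylsilane | CCCCCCCCC[C@H](B1OC(C)(C)C(C)(C)O1)C[C@@H](B1OC(C)(C)C(C)(C)O1)C[C@H](O[Si](C)(C)C(C)(C)C)C[C@@H]1CC=C[C@H](OC)O1 | intermediate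
14 | (2S,4R,6S)-2-(tert-butyldimethylsilyloxy)-1-[(2S,6R)-6-methoxy-3,6-dihydro-2H-pyran-2-yl]pentadecane-4,6-diol | CCCCCCCCC[C@H](O)C[C@@H](O)C[C@H](O[Si](C)(C)C(C)(C)C)C[C@@H]1CC=C[C@H](OC)O1 | intermediate
15 | (6S)-6-[(2S,4R,6S)-2-(tert-butyldimethylsilyloxy)-4,6-dihydroxypentadecyl]-5,6-dihydro-2H-pyran-2-ol (anomer mixture) | CCCCCCCCC[C@H](O)C[C@@H](O)C[C@H](O[Si](C)(C)C(C)(C)C)C[C@@H]1CC=CC(O)O1 | intermediate
16 | (6S)-6-[(2S,4R,6S)-2-(tert-butyldimethylsilyloxy)-4,6-dihydroxypentadecyl]-5,6-dihydro-2H-pyran-2-one | CCCCCCCCC[C@H](O)C[C@@H](O)C[C@H](O[Si](C)(C)C(C)(C)C)C[C@@H]1CC=CC(=O)O1 | intermediate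
17 | (6S)-6-[(2S,4R,6S)-2,4,6-trihydroxypentadecyl]-5,6-dihydro-2H-pyran-2-one | CCCCCCCCC[C@H](O)C[C@@H](O)C[C@H](O)C[C@@H]1CC=CC(=O)O1 | target

Total step count: 10. Longest linear sequence: 9 steps (steps 2–10, from 3 and 4); step 1 is a one-step branch that joins at step 7.

Steps most likely to fail

Step 7. The carbenoid may discriminate incompletely between the primary and the secondary boron, or the 1,2-shift may be slow and lose out to decomposition of the boronate complex. The fallback sets out from 10 and returns at 14. Oxidation of 10 (NaOH, H2O2) should give (2S,4S)-4-(tert-butyldimethylsilyloxy)-5-[(2S,6R)-6-methoxy-3,6-dihydro-2H-pyran-2-yl]pentane-1,2-diol F1. Selective sulfonylation of the primary hydroxyl (TsCl, Et3N, Bu2SnO cat.) gives the primary tosylate F2, and K2CO3 in methanol closes it to the terminal (S)-epoxide F3 with C4' unchanged. Decanal and propane-1,3-dithiol (BF3·OEt2) give 2-nonyl-1,3-dithiane F4. Its lithio derivative (nBuLi, THF) opens F3 at C5' in a Corey–Seebach alkylation, again forming the C5'–C6' bond, to the hydroxy dithiane F5. Dithiane removal (MeI, CaCO3, MeCN/H2O) gives the β-hydroxy ketone F6. Evans–Saksena reduction (Me4NBH(OAc)3, MeCN/AcOH, −30 °C) then sets the new hydroxyl anti to the C4' hydroxyl and should give 14.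

Step 8. The silyl ether may be lost under the acid, after which the C2' hydroxyl closes onto C2 to a bridged acetal; the lactol may also open and isomerise to the (E)-enal. The fallback sets out from 14 and returns at 17, avoiding the free lactol. Silylation of both carbinols (TBSOTf, 2,6-lutidine) gives the tris(silyl ether) acetal F7. Direct oxidation of the allylic methyl acetal with pyridinium chlorochromate, [C5H5NH][CrO3Cl], in CH2Cl2 gives the tris(silyl) lactone F8. Aqueous HF in MeCN removes the three silyl groups to give 17.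

Step 6. The facial selectivity at C4' may be poor, or the platinum catalyst may attack the ring alkene or the allylic acetal. The fallback sets out from 9 and returns at 14; it uses the alkene as a masked methyl ketone and replaces both steps 6 and 7. Wacker oxidation (PdCl2, CuCl, O2, DMF/H2O) gives the methyl ketone (4R)-4-(tert-butyldimethylsilyloxy)-5-[(2S,6R)-6-methoxy-3,6-dihydro-2H-pyran-2-yl]pentan-2-one F9. Its boron enolate (the Ipc2BCl antipode that gives the (6'S) carbinol, Et3N, Et2O, −78 °C) adds to decanal under reagent control. The silyl ether exerts little 1,5-bias, so the selectivity is expected to be modest and to need chromatographic separation. This gives the aldol (2R,6S)-2-(tert-butyldimethylsilyloxy)-6-hydroxy-1-[(2S,6R)-6-methoxy-3,6-dihydro-2H-pyran-2-yl]pentadecan-4-one F10. Evans–Saksena reduction (Me4NBH(OAc)3) then gives the anti diol 14.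

Further compounds
F1 | step 7 | (2S,4S)-4-(tert-butyldimethylsilyloxy)-5-[(2S,6R)-6-methoxy-3,6-dihydro-2H-pyran-2-yl]pentane-1,2-diol | OC[C@@H](O)C[C@H](O[Si](C)(C)C(C)(C)C)C[C@@H]1CC=C[C@H](OC)O1
F2 | step 7 | (2S,4S)-4-(tert-butyldimethylsilyloxy)-2-hydroxy-5-[(2S,6R)-6-methoxy-3,6-dihydro-2H-pyran-2-yl]pentyl 4-methylbenzenesulfonate | Cc1ccc(cc1)S(=O)(=O)OC[C@@H](O)C[C@H](O[Si](C)(C)C(C)(C)C)C[C@@H]1CC=C[C@H](OC)O1
F3 | step 7 | tert-butyl({(2R)-1-[(2S,6R)-6-methoxy-3,6-dihydro-2H-pyran-2-yl]-3-[(2S)-oxiran-2-yl]propan-2-yl}oxy)dimethylsilane | C1O[C@H]1C[C@H](O[Si](C)(C)C(C)(C)C)C[C@@H]2CC=C[C@H](OC)O2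
F4 | step 7 | 2-nonyl-1,3-dithiane | CCCCCCCCCC1SCCCS1
F5 | step 7 | (2S,4S)-4-(tert-butyldimethylsilyloxy)-5-[(2S,6R)-6-methoxy-3,6-dihydro-2H-pyran-2-yl]-1-(2-nonyl-1,3-dithian-2-yl)pentan-2-ol | CCCCCCCCCC1(C[C@@H](O)C[C@H](O[Si](C)(C)C(C)(C)C)C[C@@H]2CC=C[C@H](OC)O2)SCCCS1
F6 | step 7 | (2S,4S)-2-(tert-butyldimethylsilyloxy)-4-hydroxy-1-[(2S,6R)-6-methoxy-3,6-dihydro-2H-pyran-2-yl]pentadecan-6-one | CCCCCCCCCC(=O)C[C@@H](O)C[C@H](O[Si](C)(C)C(C)(C)C)C[C@@H]1CC=C[C@H](OC)O1
F7 | step 8 | (2S,6R)-2-[(2R,4R,6S)-2,4,6-tris(tert-butyldimethylsilyloxy)pentadecyl]-6-methoxy-3,6-dihydro-2H-pyran | CCCCCCCCC[C@H](O[Si](C)(C)C(C)(C)C)C[C@@H](O[Si](C)(C)C(C)(C)C)C[C@H](O[Si](C)(C)C(C)(C)C)C[C@@H]1CC=C[C@H](OC)O1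
F8 | step 8 | (6S)-6-[(2R,4R,6S)-2,4,6-tris(tert-butyldimethylsilyloxy)pentadecyl]-5,6-dihydro-2H-pyran-2-one | CCCCCCCCC[C@H](O[Si](C)(C)C(C)(C)C)C[C@@H](O[Si](C)(C)C(C)(C)C)C[C@H](O[Si](C)(C)C(C)(C)C)C[C@@H]1CC=CC(=O)O1
F9 | step 6 | (4R)-4-(tert-butyldimethylsilyloxy)-5-[(2S,6R)-6-methoxy-3,6-dihydro-2H-pyran-2-yl]pentan-2-one | CC(=O)C[C@H](O[Si](C)(C)C(C)(C)C)C[C@@H]1CC=C[C@H](OC)O1
F10 | step 6 | (2R,6S)-2-(tert-butyldimethylsilyloxy)-6-hydroxy-1-[(2S,6R)-6-methoxy-3,6-dihydro-2H-pyran-2-yl]pentadecan-4-one | CCCCCCCCC[C@H](O)CC(=O)C[C@H](O[Si](C)(C)C(C)(C)C)C[C@@H]1CC=C[C@H](OC)O1
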